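Retrosynthesis: the allyl–C(para) bond of ring A (the phenol ring) is cut first, back to an O-allyl ether (para-Claisen); C7–O is then traced back to C7–B; last, the C8–ring A and C7–B bonds are cut together across an alkene.
Enabling feature: ring B (the 3,4-dimethoxyphenyl ring), benzylic C7, C8 and the C9 methyl are, atom for atom, (E)-1,2-dimethoxy-4-(prop-1-enyl)benzene. Only an oxygen on C7 and ring A on C8 are missing, and both sit on the same face of the former double bond.
Forward: no ring is formed. Benzyl-protected ring A and boron are joined to the propenyl chain in one nickel-catalysed three-component step, followed by C–B to C–OH oxidation, debenzylation, O-allylation and a para-Claisen shift.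
Stereochemistry: the C7/C8 relative configuration comes from syn addition to the (E)-alkene, the absolute configuration from a chiral bis(oxazoline) on nickel, and C7 is carried through the C–B oxidation with retention.

Key step: step 2

Remark: read from the SMILES, the target is (7S,8S), i.e. (1S,2S) in propan-1-ol numbering with C1 = C7 and C2 = C8.
Remark: the phenol is carried as a benzyl ether because it is inert to KOMe, small next to the C–Br bond, and removable by neutral hydrogenolysis before any alkene is present.
Remark: isomerically pure (E)-alkene is required, since syn addition to the (Z)-isomer would give the C7/C8 diastereomer.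
Remark: the facial sense induced by the ligand cannot be predicted; the enantiomer that gives 5 would be chosen once a first run shows the sense.

Step 1
Reactants: 1 2-bromo-6-methoxyphenol
Product: 2 2-(benzyloxy)-1-bromo-3-methoxybenzene
Conditions: BnBr, K2CO3, DMF, rt
Reagents that add atoms: benzyl bromide, BrCc1ccccc1
Why: Williamson etherification of the phenoxide with a reactive benzylic halide; no stereocentre is involved.

Step 2
Reactants: 3 (E)-methylisoeugenol [(E)-1,2-dimethoxy-4-(prop-1-enyl)benzene]; 2 2-(benzyloxy)-1-bromo-3-methoxybenzene; 4 bis(pinacolato)diboron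
Product: 5 2-[(1S,2R)-2-[2-(benzyloxy)-3-methoxyphenyl]-1-(3,4-dimethoxyphenyl)propyl]-4,4,5,5-tetramethyl-1,3,2-dioxaborolane
Conditions: NiCl2(dimethoxyethane) (10 mol%), C2-symmetric 4,4'-dibenzyl-4,4',5,5'-tetrahydro-2,2'-bioxazole (12 mol%) as the single enantiomer that leads to 5, KOMe, THF/DMA 9:1, 30 °C
Reagents that add atoms: none
Why: Proposed new method: methoxide-activated 4 converts the ligated nickel bromide (monovalent nickel) into a nickel boryl, which adds syn across the alkene of 3 with boron on benzylic C7 and nickel on C8; oxidative addition of 2 at this alkylnickel gives an alkyl(aryl) complex of trivalent nickel, and C–C reductive elimination with retention forms the C8–ring A bond and returns the nickel bromide. The closest known reaction type is the racemic, ligand-free nickel-catalysed three-component arylboration of alkenylarenes with aryl bromides and B2pin2, which is syn-stereospecific and places boron on the benzylic carbon; new here is the chiral bis(oxazoline), which has to outrun that ligand-free channel, hence THF as bulk solvent with little DMA. No ring is closed. The relative configuration at C7 and C8 is fixed by the (E)-geometry of 3 together with syn delivery of boron and aryl, and the absolute configuration by the alkene face that the chiral nickel boryl selects during insertion. The step needs regioselectivity (boron to C7), which the aryl-conjugated alkene supplies as in the racemic reaction, and chemoselectivity, secured because 3 carries no other alkene (the allyl group comes later), 2 carries a single C–Br bond, and the benzyl ether is inert to KOMe.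

Step 3
Reactants: 5 the (1S,2R) benzylic pinacol boronate
Product: 6 (1S,2S)-2-[2-(benzyloxy)-3-methoxyphenyl]-1-(3,4-dimethoxyphenyl)propan-1-ol
Conditions: H2O2 (30% aq.), NaOH (3 M aq.), THF, 0 °C to rt
Reagents that add atoms: hydrogen peroxide, OO
Why: Alkaline peroxide oxidation of a secondary alkylboronic ester, in which C7 migrates from boron to oxygen with retention; the descriptor at C8 changes from R to S only because the CIP priorities change, and the ethers are untouched.

Step 4
Reactants: 6 the (1S,2S) benzyl ether alcohol
Product: 7 2-[(1S,2S)-1-(3,4-dimethoxyphenyl)-1-hydroxypropan-2-yl]-6-methoxyphenol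
Conditions: H2 (1 atm), Pd/C (10% palladium on carbon), EtOAc, rt
Reagents that add atoms: none
Why: Hydrogenolysis of an aryl benzyl ether in a neutral solvent should be faster than cleavage of the secondary benzylic C7–O bond, which normally needs acid; no alkene is present yet and neither stereocentre is touched.

Step 5
Reactants: 7 the phenol diol
Product: 8 (1S,2S)-1-(3,4-dimethoxyphenyl)-2-[3-methoxy-2-(prop-2-en-1-yloxy)phenyl]propan-1-ol
Conditions: allyl bromide, K2CO3, acetone, reflux
Reagents that add atoms: allyl bromide, C=CCBr
Why: Williamson O-allylation; carbonate deprotonates only the phenol, so the secondary alcohol at C7 should remain free.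

Step 6
Reactants: 8 the allyl aryl ether
Product: 11 4-allyl-2-[(1S,2S)-1-(3,4-dimethoxyphenyl)-1-hydroxypropan-2-yl]-6-methoxyphenol (target), via ortho-allyl cyclohexadienone 9 (not isolated), via para-allyl cyclohexadienone 10 (not isolated)
Conditions: PhNEt2, 190 °C, argon, sealed tube
Reagents that add atoms: none
Why: Aromatic para-Claisen rearrangement: the first [3,3] shift to a blocked ortho carbon gives dienone 9, which cannot enolise; a Cope [3,3] shift relays the allyl group to the para carbon (10), and tautomerisation restores the phenol. Both ortho positions are substituted, so para is the only outlet; the amine solvent buffers acid and C7 and C8 are not involved.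

Compound list
1 | 2-bromo-6-methoxyphenol | COc1cccc(Br)c1O | starting material
2 | 2-(benzyloxy)-1-bromo-3-methoxybenzene | COc1cccc(Br)c1OCc1ccccc1 | intermediate
3 | (E)-methylisoeugenol, (E)-1,2-dimethoxy-4-(prop-1-enyl)benzene | C/C=C/c1ccc(OC)c(OC)c1 | starting material
4 | bis(pinacolato)diboron | CC1(C)OB(OC1(C)C)B1OC(C)(C)C(C)(C)O1 | starting material
5 | 2-[(1S,2R)-2-[2-(benzyloxy)-3-methoxyphenyl]-1-(3,4-dimethoxyphenyl)propyl]-4,4,5,5-tetramethyl-1,3,2-dioxaborolane | COc1cccc([C@H](C)[C@H](B2OC(C)(C)C(C)(C)O2)c2ccc(OC)c(OC)c2)c1OCc1ccccc1 | intermediate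
6 | (1S,2S)-2-[2-(benzyloxy)-3-methoxyphenyl]-1-(3,4-dimethoxyphenyl)propan-1-ol | COc1cccc([C@H](C)[C@H](O)c2ccc(OC)c(OC)c2)c1OCc1ccccc1 | intermediate
7 | 2-[(1S,2S)-1-(3,4-dimethoxyphenyl)-1-hydroxypropan-2-yl]-6-methoxyphenol | COc1cccc([C@H](C)[C@H](O)c2ccc(OC)c(OC)c2)c1O | intermediate
8 | (1S,2S)-1-(3,4-dimethoxyphenyl)-2-[3-methoxy-2-(prop-2-en-1-yloxy)phenyl]propan-1-ol | COc1cccc([C@H](C)[C@H](O)c2ccc(OC)c(OC)c2)c1OCC=C | intermediate
9 | 6-allyl-2-[(1S,2S)-1-(3,4-dimethoxyphenyl)-1-hydroxypropan-2-yl]-6-methoxycyclohexa-2,4-dien-1-one (both epimers at the ring carbon bearing allyl and methoxy) | C=CCC1(OC)C=CC=C([C@H](C)[C@H](O)c2ccc(OC)c(OC)c2)C1=O | intermediate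
10 | 4-allyl-2-[(1S,2S)-1-(3,4-dimethoxyphenyl)-1-hydroxypropan-2-yl]-6-methoxycyclohexa-2,5-dien-1-one (both epimers at the allyl-bearing ring carbon) | C=CCC1C=C(OC)C(=O)C([C@H](C)[C@H](O)c2ccc(OC)c(OC)c2)=C1 | intermediate
11 | 4-allyl-2-[(1S,2S)-1-(3,4-dimethoxyphenyl)-1-hydroxypropan-2-yl]-6-methoxyphenol | C=CCc1cc(OC)c(O)c([C@H](C)[C@H](O)c2ccc(OC)c(OC)c2)c1 | target

Total step count: 6.
Longest linear sequence: 6 steps (1 → 2 → 5 → 6 → 7 → 8 → 11); 5 steps from alkene 3.

Steps most likely to fail

1. Step 2 (proposed new method). The ligand-free racemic channel may compete and erode facial selectivity. The ligated C8-nickel intermediate may undergo β-hydride elimination and chain walking before it captures the aryl group. The ortho-alkoxy aryl bromide may also be taken up slowly. Fallback by known chemistry, setting out again from 2, 3 and 4: the ligand-free arylboration (NiCl2(dimethoxyethane), KOMe, DMA, 30 °C) should give the racemic syn boronate F1, and H2O2/NaOH should convert it into the racemic alcohol F2. Esterification with (R)-2-methoxy-2-phenylacetic acid (DCC, DMAP, CH2Cl2) should give the O-methylmandelate of the (1S,2S) alcohol F3 and the O-methylmandelate of the (1R,2R) alcohol F4. These diastereomers would be separated on silica and assigned by the usual shielding analysis of such esters. Methanolysis of F3 (catalytic K2CO3, MeOH) returns to the route at 6.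

2. Step 6. At 190 °C the electron-rich benzylic alcohol may ionise, leading to closure onto the freed phenol or to dehydration, or the relay to the para carbon may stall. Fallback setting out from phenol 7: para-bromination of the free phenol (N-bromosuccinimide, MeCN, 0 °C; both ortho positions are occupied) should give the bromophenol F5. A Migita–Kosugi–Stille coupling with allyltributylstannane (Pd(PPh3)4, toluene, 100 °C) then installs the allyl group and arrives directly at 11; steps 5 and 6 are not needed.

3. Step 4. Over-reduction may occur, i.e. hydrogenolytic loss of the C7 hydroxyl activated by ring B. Fallback setting out from boronate 5, with the order of operations changed: hydrogenolysis (H2, Pd/C, EtOAc) at the boronate stage, where no benzylic C–O bond exists and the C–B bond is inert, should give the phenol boronate F6. Mild oxidation (NaBO3·4H2O, THF/H2O, rt) then forms the C7–OH bond with retention and rejoins the route at 7.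

Further compounds
F1 | step 2 | racemic syn boronate, (1S,2R) and (1R,2S) enantiomers of 5 in equal parts | COc1cccc([C@H](C)[C@H](B2OC(C)(C)C(C)(C)O2)c2ccc(OC)c(OC)c2)c1OCc1ccccc1.COc1cccc([C@@H](C)[C@@H](B2OC(C)(C)C(C)(C)O2)c2ccc(OC)c(OC)c2)c1OCc1ccccc1
F2 | step 2 | racemic alcohol, (1S,2S) and (1R,2R) enantiomers of 6 in equal parts | COc1cccc([C@H](C)[C@H](O)c2ccc(OC)c(OC)c2)c1OCc1ccccc1.COc1cccc([C@@H](C)[C@@H](O)c2ccc(OC)c(OC)c2)c1OCc1ccccc1
F3 | step 2 | (1S,2S)-2-[2-(benzyloxy)-3-methoxyphenyl]-1-(3,4-dimethoxyphenyl)propyl (R)-2-methoxy-2-phenylacetate | COc1cccc([C@H](C)[C@H](OC(=O)[C@H](OC)c2ccccc2)c2ccc(OC)c(OC)c2)c1OCc1ccccc1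
F4 | step 2 | (1R,2R)-2-[2-(benzyloxy)-3-methoxyphenyl]-1-(3,4-dimethoxyphenyl)propyl (R)-2-methoxy-2-phenylacetate | COc1cccc([C@@H](C)[C@@H](OC(=O)[C@H](OC)c2ccccc2)c2ccc(OC)c(OC)c2)c1OCc1ccccc1
F5 | step 6 | 4-bromo-2-[(1S,2S)-1-(3,4-dimethoxyphenyl)-1-hydroxypropan-2-yl]-6-methoxyphenol | COc1cc(Br)cc([C@H](C)[C@H](O)c2ccc(OC)c(OC)c2)c1O
F6 | step 4 | 2-[(1S,2R)-1-(3,4-dimethoxyphenyl)-1-(4,4,5,5-tetramethyl-1,3,2-dioxaborolan-2-yl)propan-2-yl]-6-methoxyphenol | COc1cccc([C@H](C)[C@H](B2OC(C)(C)C(C)(C)O2)c2ccc(OC)c(OC)c2)c1O
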